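Late in a run the open intermediate gives way to target: in the north-west run it sinks from 75.2% at 2.50 min to 60.5% at 8.00 min, while target climbs from 9.8% to 27.1%. So we count how often the catalyst has turned over by the end of a flask.

| flask | substrate | coupling partner | free catalyst | remark | time |
|---|---|---|---|---|---|
| south-east | 0.10 M | 0.10 M | 15 mM | run made earlier |  |
| south | 0.10 M | 0.10 M | 21 mM | run made earlier |  |
| north-west | 0.10 M | 0.10 M | 33 mM | run made earlier |  |
| Thursday's | 0.10 M (fed, over 10.0 min) | 0.100 M | 15 mM | all but substrate at the start; substrate goes in evenly over 10.0 min, the run ends at 10 min | 10 min |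
| Tuesday's | 0.10 M | 0.100 M (fed, over 10.0 min) | 15 mM | all but coupling partner at the start; coupling partner goes in evenly over 10.0 min, the run ends at 10 min | 10 min |
| Monday's | 0.10 M | 0.100 M | 15 mM | a closed flask charged with all of it at once and left for 10 min | 10 min |
| Wednesday's | 0.10 M | 0.100 M | 15 mM | one stirred flow tank at steady state, fed with the mixture as stated, mean residence time 10 min |  |

- the set-up with the highest amount of open intermediate at the outlet or at the end, in percent of the substrate put in ("none" if the first two lie within 2 percentage points) (Thursday's / Tuesday's / Monday's / Wednesday's / none)
- amount of open intermediate at the outlet or at the end, in percent of the substrate put in, Thursday's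
- amount of open intermediate at the outlet or at the end, in percent of the substrate put in, Tuesday's
- amount of open intermediate at the outlet or at the end, in percent of the substrate put in, Monday's
- amount of open intermediate at the outlet or at the end, in percent of the substrate put in, Wednesday's

- a species is counted by the substrate in it: one idle adduct counts as two
- amounts and yields of target count idle adduct too
- the stated concentrations are those of everything mixed, before any reaction; amounts are the same in each set-up
- candidate steps: substrate + free catalyst -> spent catalyst; coupling partner + target -> over-reaction product; substrate + free catalyst -> free catalyst + open intermediate; free catalyst + open intermediate <-> catalyst intermediate; substrate + target <-> idle adduct; coupling partner + catalyst intermediate -> free catalyst + target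
- the feed brings no volume worth counting
- the earlier runs were made in a closed, stirred flask
- in an amount of target, one idle adduct counts as one target

| run | time / min | open intermediate / % | target / % | substrate / % |
|---|---|---|---|---|
| south-east | 0.833 | 37.8 | 2.6 | 55.5 |
| south-east | 2.50 | 68.0 | 3.4 | 23.4 |
| south-east | 5.00 | 78.4 | 8.3 | 7.7 |
| south-east | 8.00 | 78.4 | 11.1 | 2.1 |
| south-east | 10.0 | 75.7 | 15.3 | 1.4 |
| south | 0.667 | 42.3 | 2.2 | 54.0 |
| south | 2.00 | 70.1 | 3.2 | 19.9 |
| south | 4.00 | 77.9 | 7.4 | 5.5 |
| south | 6.00 | 77.3 | 12.8 | 1.2 |
| south | 8.00 | 72.5 | 18.2 | 0 |
| north-west | 0.667 | 53.9 | 0.3 | 35.4 |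
| north-west | 1.33 | 70.6 | 2.9 | 14.4 |
| north-west | 2.50 | 75.2 | 9.8 | 5.7 |
| north-west | 4.00 | 74.6 | 14.1 | 0.8 |
| north-west | 8.00 | 60.5 | 27.1 | 1.0 |

(standard deviation of a reading: 1 percentage point)

We read the last row of each table, as target made per catalyst charged per minute. South-east gives 0.102 min⁻¹, south 0.108 min⁻¹ and north-west 0.103 min⁻¹. These lie close although the catalyst charge differs, so we carry their mean 0.104 min⁻¹ as the turnover frequency, target made per catalyst charged per minute.

Monday's repeats the south-east recipe, so its catalyst makes 1.04 turnovers, worth 15.6% target, and its open intermediate should match the last reading, 75.7%.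

Tuesday's starts with the same charge of substrate, but the feed brings [coupling partner] up evenly from zero, so, with little of it used, we take it to average half its charge. If turnovers go with [coupling partner], Tuesday's makes 0.520 turnovers and 7.80% target. Taking the target not made to stay as open intermediate, our reckoning is 83.5%.

The forecast names Tuesday's as best, with 83% there, 76% for Monday's, 65% for Thursday's and 63% for Wednesday's. Its ground for Tuesday's is “coupling partner arrives gradually, so target roughly halves”. Our figure stands 0.50 percentage points above its Tuesday's.

The flask gives Tuesday's as best, at 82.7%, with Monday's at 76.2%, Thursday's at 65.1% and Wednesday's at 60.9%, so the forecast held. Tuesday's also holds 0.874% of over-reaction product, which our count of target does not contain, and that step makes no difference to Tuesday's open intermediate. The 8.86% of target in Tuesday's comes to 0.591 turnovers, against the 0.520 we counted.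

    substrate + free catalyst → spent catalyst (k = 0.0298 L mol⁻¹ s⁻¹)
    coupling partner + target → over-reaction product (k = 0.00744 L mol⁻¹ s⁻¹)
    substrate + free catalyst → free catalyst + open intermediate (k = 0.811 L mol⁻¹ s⁻¹)
    free catalyst + open intermediate ⇌ catalyst intermediate (K = 4.60 L mol⁻¹, k = 0.325 L mol⁻¹ s⁻¹)
    substrate + target ⇌ idle adduct, settled at all times (K = 30.8 L mol⁻¹)
    coupling partner + catalyst intermediate → free catalyst + target (k = 0.118 L mol⁻¹ s⁻¹)

The neighbour of Tuesday's fed with 0.025 M of coupling partner has a quarter of the charge, so the count gives 0.130 turnovers and 1.96% target. Computed, that flask holds 2.57% of target and 89.5% of open intermediate.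

(The numbers in the tables were computed with constants of no real substance, noise included.)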